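The 1,2-dioxane ring holds its O1–O2 bond between two quaternary carbons, C3 and C6, whose methyl groups are trans. Trimming both side chains to CH2OH therefore reveals a C2-symmetric diol. The plan rests on cutting both ring C–O bonds (C3–O2 and C6–O1) back to hydrogen peroxide and a C2-symmetric (S,S)-bis(2-methyloxirane) joined by an ethylene tether. In one operation H2O2 opens one oxirane at its tertiary carbon and the resulting hydroperoxide closes onto the other. This forms the ring and sets both stereocentres by double inversion. The bis-epoxide comes from (S)-citramalic acid by Kolbe dimerisation, and the two arms are then grown by olefination.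

Key step: step 6

Assumption: the comments use target numbering O1, O2, C3 (propanoic acid arm), C4, C5, C6 (8-phenyloctyl arm), which makes the target the (3R,6S) isomer; compounds 1, 7, 12 and 18 are taken as catalogue chemicals.

Step 1
Reactants: 1 (S)-citramalic acid
Product: 2 2-[(4S)-2,2,4-trimethyl-5-oxo-1,3-dioxolan-4-yl]acetic acid
Conditions: Me2C(OMe)2, TsOH·H2O (cat.), acetone, rt
Reagents that add atoms: 2,2-dimethoxypropane, COC(C)(C)OC
Why: Acid-catalysed acetal exchange (acetonide formation) ties the tertiary hydroxyl to the neighbouring carboxyl as a five-membered dioxolanone, preferred over the six-membered alternative through the distal carboxyl, so only the CH2CO2H group needed for electrolysis stays free and the stereocentre loses no bond.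

Step 2
Reactants: 2 2-[(4S)-2,2,4-trimethyl-5-oxo-1,3-dioxolan-4-yl]acetic acid (two molecules)
Product: 3 (5S,5'S)-5,5'-(ethane-1,2-diyl)bis(2,2,5-trimethyl-1,3-dioxolan-4-one)
Conditions: anodic oxidation, Pt anode/Pt cathode, undivided cell, MeOH, Et3N (0.05–0.1 equiv), high current density, 10–20 °C, stopped before the medium turns basic
Reagents that add atoms: none
Why: Kolbe electrolysis of the partly neutralised acid gives a primary neopentyl-type radical that resists further oxidation and dimerises at the platinum anode to form the central CH2–CH2 bond (future C4–C5); the stereocentres lie one atom from the radical site and are retained, and any minor enantiomer is diverted mainly into a separable meso dimer.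

Step 3
Reactants: 3 (5S,5'S)-5,5'-(ethane-1,2-diyl)bis(2,2,5-trimethyl-1,3-dioxolan-4-one)
Product: 4 (2S,5S)-2,5-dimethylhexane-1,2,5,6-tetraol
Conditions: LiAlH4, THF, 0 °C to rt; Na2SO4·10H2O quench, salts extracted with hot THF
Reagents that add atoms: none
Why: Hydride reduction of both lactone-type carbonyls collapses each dioxolanone to a primary/tertiary 1,2-diol with loss of acetone (itself reduced), breaks no bond to a stereocentre, and the non-aqueous quench avoids losing the water-soluble tetraol.

Step 4
Reactants: 4 (2S,5S)-2,5-dimethylhexane-1,2,5,6-tetraol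
Product: 5 (2S,5S)-2,5-dihydroxy-2,5-dimethylhexane-1,6-diyl bis(4-methylbenzenesulfonate)
Conditions: TsCl (2.1 equiv), pyridine, 0 °C
Reagents that add atoms: 4-toluenesulfonyl chloride, Cc1ccc(cc1)S(=O)(=O)Cl
Why: Chemoselective sulfonylation, since only the primary hydroxyls react under these conditions while the tertiary carbinols stay inert, and the bis-tosylate offers a crystallisation point where traces of meso isomer can be purged.

Step 5
Reactants: 5 (2S,5S)-2,5-dihydroxy-2,5-dimethylhexane-1,6-diyl bis(4-methylbenzenesulfonate)
Product: 6 (2S,2'S)-2,2'-(ethane-1,2-diyl)bis(2-methyloxirane)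
Conditions: K2CO3, MeOH, 0 °C to rt
Reagents that add atoms: none
Why: Intramolecular Williamson etherification (3-exo-tet) in which each tertiary alkoxide displaces the adjacent primary tosylate far faster than any remote one, so the C–O bonds at the stereocentres persist and the (S,S) configuration is retained.

Step 6
Reactants: 6 (2S,2'S)-2,2'-(ethane-1,2-diyl)bis(2-methyloxirane); 7 hydrogen peroxide
Product: 9 [(3R,6R)-3,6-dimethyl-1,2-dioxane-3,6-diyl]dimethanol, via hydroperoxy epoxide 8 (not isolated)
Conditions: H2O2 (dried Et2O solution, 2–3 equiv), H3PMo12O40 (5 mol %), Et2O, ca. 0.03 M in 6, 0 °C to rt, blast shield, solution never concentrated before excess H2O2 is washed out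
Reagents that add atoms: none
Why: Proposed new method: H3PMo12O40, a strongly acidic cluster of hexavalent molybdenum that also binds peroxides, should activate one oxirane of 6 so that H2O2 attacks its tertiary carbon from the rear in a loose SN2 opening to give 8, whose terminal OOH oxygen then opens the second activated oxirane at its tertiary carbon in the same flask. The closest known reaction types are molybdenum-catalysed perhydrolysis of 2,2-disubstituted epoxides to beta-hydroxy tertiary hydroperoxides, invertive opening of enantioenriched tertiary oxetanes by H2O2, and acid-promoted cyclisation of hydroperoxy epoxides to 1,2-dioxanes; untested is the tandem use of both oxygens of one H2O2 molecule on a bis-epoxide. The 1,2-dioxane ring closes 6-exo-tet, since the ethylene tether puts the electrophilic carbon at the sixth position counted from the attacking oxygen and the breaking C–O bond lies outside the new ring. Both new stereocentres (future C3 and C6) are under substrate control: each arises by Walden inversion of an (S)-configured oxirane carbon, so (S,S)-6 should map onto (R,R)-9 with trans methyls, and the C2 axis makes it immaterial which oxirane reacts first. Needed are tertiary-over-primary regioselectivity, secured by the methyl/alkyl-stabilised positive charge that develops under acid activation, and peroxide-over-hydroxyl chemoselectivity in the closure (the liberated CH2OH could form a tetrahydropyran, likewise 6-exo), secured by the alpha-effect nucleophilicity of OOH and its preferential coordination to molybdenum. Moderate dilution and only a small excess of H2O2 should keep the unimolecular closure ahead of a second perhydrolysis.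

Step 7
Reactants: 9 [(3R,6R)-3,6-dimethyl-1,2-dioxane-3,6-diyl]dimethanol
Product: 10 [(3R,6R)-6-{[(tert-butyldimethylsilyl)oxy]methyl}-3,6-dimethyl-1,2-dioxan-3-yl]methanol
Conditions: TBSCl (0.9 equiv), imidazole, CH2Cl2/DMF, 0 °C; recovered diol and over-silylated material recycled
Reagents that add atoms: tert-butyldimethylsilyl chloride, CC(C)(C)[Si](C)(C)Cl
Why: Statistical monosilylation in which the two hydroxymethyl groups are homotopic under the C2 axis, so reaction at either gives the same single stereoisomer, while a slight deficit of TBSCl under a weak amine base curbs double silylation and avoids a free alkoxide beta to the peroxide.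

Step 8
Reactants: 10 [(3R,6R)-6-{[(tert-butyldimethylsilyl)oxy]methyl}-3,6-dimethyl-1,2-dioxan-3-yl]methanol
Product: 11 (3R,6R)-6-{[(tert-butyldimethylsilyl)oxy]methyl}-3,6-dimethyl-1,2-dioxane-3-carbaldehyde
Conditions: Dess–Martin periodinane, CH2Cl2, 0 °C to rt
Reagents that add atoms: none
Why: Dess–Martin oxidation runs under near-neutral, non-reducing conditions that leave the O–O bond and the silyl ether alone, and the alpha-peroxy aldehyde has a quaternary alpha-carbon and so cannot enolise or epimerise.

Step 9
Reactants: 12 (7-bromoheptyl)benzene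
Product: 13 (7-phenylheptyl)triphenylphosphonium bromide
Conditions: PPh3, MeCN, reflux; salt recrystallised free of PPh3
Reagents that add atoms: triphenylphosphine, c1ccc(cc1)P(c1ccccc1)c1ccccc1
Why: SN2 quaternisation of triphenylphosphine by an unhindered primary bromide, with recrystallisation removing free phosphine that should not meet the peroxide later.

Step 10
Reactants: 11 (3R,6R)-6-{[(tert-butyldimethylsilyl)oxy]methyl}-3,6-dimethyl-1,2-dioxane-3-carbaldehyde; 13 (7-phenylheptyl)triphenylphosphonium bromide
Product: 15 tert-butyl({(3R,6R)-3,6-dimethyl-6-[(1Z)-8-phenyloct-1-en-1-yl]-1,2-dioxan-3-yl}methoxy)dimethylsilane, via phosphorus ylide 14 (not isolated)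
Conditions: 13, NaN(SiMe3)2, THF, 0 °C; then 11, −78 °C to 0 °C
Reagents that add atoms: none
Why: Wittig olefination in which the lithium-free non-stabilised ylide adds to the unenolisable aldehyde by direct oxaphosphetane formation, which avoids a long-lived betaine alkoxide beta to the O–O bond (Grob-type fragmentation), while the di-tertiary peroxide is too shielded for attack by the ylide; Z geometry is expected but does not matter because step 14 saturates the alkene.

Step 11
Reactants: 15 tert-butyl({(3R,6R)-3,6-dimethyl-6-[(1Z)-8-phenyloct-1-en-1-yl]-1,2-dioxan-3-yl}methoxy)dimethylsilane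
Product: 16 {(3R,6R)-3,6-dimethyl-6-[(1Z)-8-phenyloct-1-en-1-yl]-1,2-dioxan-3-yl}methanol
Conditions: Bu4NF/AcOH (1:1), THF, 0 °C to rt
Reagents that add atoms: none
Why: Fluoride-driven desilylation, buffered with acetic acid so the released oxygen is protonated at once, and harmless to a peroxide that has no alpha-hydrogen and so cannot undergo Kornblum–DeLaMare cleavage.

Step 12
Reactants: 16 {(3R,6R)-3,6-dimethyl-6-[(1Z)-8-phenyloct-1-en-1-yl]-1,2-dioxan-3-yl}methanol
Product: 17 (3R,6R)-3,6-dimethyl-6-[(1Z)-8-phenyloct-1-en-1-yl]-1,2-dioxane-3-carbaldehyde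
Conditions: Dess–Martin periodinane, CH2Cl2, 0 °C to rt
Reagents that add atoms: none
Why: A second Dess–Martin oxidation, to which the Z-alkene, the arene and the peroxide are all inert, again gives an aldehyde on a quaternary carbon that cannot epimerise.

Step 13
Reactants: 17 (3R,6R)-3,6-dimethyl-6-[(1Z)-8-phenyloct-1-en-1-yl]-1,2-dioxane-3-carbaldehyde; 18 trimethyl phosphonoacetate
Product: 19 methyl (2E)-3-{(3R,6R)-3,6-dimethyl-6-[(1Z)-8-phenyloct-1-en-1-yl]-1,2-dioxan-3-yl}prop-2-enoate
Conditions: LiCl, DBU, MeCN, 0 °C to rt
Reagents that add atoms: none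
Why: Horner–Wadsworth–Emmons olefination in the Masamune–Roush mode, where lithium chelation acidifies the phosphonate enough for an amidine base, so no strong base meets the peroxide and the two-carbon ester arm is added as the E-enoate, whose geometry is erased in the next step.

Step 14
Reactants: 19 methyl (2E)-3-{(3R,6R)-3,6-dimethyl-6-[(1Z)-8-phenyloct-1-en-1-yl]-1,2-dioxan-3-yl}prop-2-enoate
Product: 20 methyl 3-[(3R,6S)-3,6-dimethyl-6-(8-phenyloctyl)-1,2-dioxan-3-yl]propanoate
Conditions: KO2CN=NCO2K (large excess, in portions), AcOH, MeOH/CH2Cl2, 0 °C to rt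
Reagents that add atoms: none
Why: Diimide reduction transfers H2 to C=C bonds in a concerted syn fashion and ignores O–O, ester and arene, unlike metal-catalysed hydrogenation, and repeated charges offset the hindrance beside the quaternary carbons; no bond at C3 or C6 changes, and the C6 descriptor switches from R to S only because the saturated chain now ranks below ring carbon C5.

Step 15
Reactants: 20 methyl 3-[(3R,6S)-3,6-dimethyl-6-(8-phenyloctyl)-1,2-dioxan-3-yl]propanoate
Product: 21 3-[(3R,6S)-3,6-dimethyl-6-(8-phenyloctyl)-1,2-dioxan-3-yl]propanoic acid (target)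
Conditions: LiOH, THF/H2O, 0 °C to rt; then 1 M HCl to pH 3
Reagents that add atoms: lithium hydroxide, [Li+].[OH-]
Why: Saponification (acyl-oxygen cleavage by hydroxide) of an unhindered methyl ester, tolerated because both peroxide carbons are quaternary and offer no proton for base-induced O–O cleavage, followed by mild acidification to the free acid.

Compound list
1 | (S)-citramalic acid, (2S)-2-hydroxy-2-methylbutanedioic acid | C[C@](O)(CC(=O)O)C(=O)O | starting material
2 | 2-[(4S)-2,2,4-trimethyl-5-oxo-1,3-dioxolan-4-yl]acetic acid | C[C@@]1(CC(=O)O)OC(C)(C)OC1=O | intermediate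
3 | (5S,5'S)-5,5'-(ethane-1,2-diyl)bis(2,2,5-trimethyl-1,3-dioxolan-4-one) | C[C@@]1(CC[C@]2(C)OC(C)(C)OC2=O)OC(C)(C)OC1=O | intermediate
4 | (2S,5S)-2,5-dimethylhexane-1,2,5,6-tetraol | C[C@@](O)(CO)CC[C@](C)(O)CO | intermediate
5 | (2S,5S)-2,5-dihydroxy-2,5-dimethylhexane-1,6-diyl bis(4-methylbenzenesulfonate) | C[C@@](O)(COS(=O)(=O)c1ccc(C)cc1)CC[C@](C)(O)COS(=O)(=O)c1ccc(C)cc1 | intermediate
6 | (2S,2'S)-2,2'-(ethane-1,2-diyl)bis(2-methyloxirane) | C[C@]1(CC[C@@]2(C)CO2)CO1 | intermediate
7 | hydrogen peroxide | OO | starting material
8 | (2R)-2-hydroperoxy-2-methyl-4-[(2S)-2-methyloxiran-2-yl]butan-1-ol | C[C@@](OO)(CC[C@@]1(C)CO1)CO | intermediate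
9 | [(3R,6R)-3,6-dimethyl-1,2-dioxane-3,6-diyl]dimethanol | C[C@]1(CO)CC[C@](C)(CO)OO1 | intermediate
10 | [(3R,6R)-6-{[(tert-butyldimethylsilyl)oxy]methyl}-3,6-dimethyl-1,2-dioxan-3-yl]methanol | C[C@]1(CO)CC[C@](C)(CO[Si](C)(C)C(C)(C)C)OO1 | intermediate
11 | (3R,6R)-6-{[(tert-butyldimethylsilyl)oxy]methyl}-3,6-dimethyl-1,2-dioxane-3-carbaldehyde | C[C@]1(C=O)CC[C@](C)(CO[Si](C)(C)C(C)(C)C)OO1 | intermediate
12 | (7-bromoheptyl)benzene | BrCCCCCCCc1ccccc1 | starting material
13 | (7-phenylheptyl)triphenylphosphonium bromide | [Br-].c1ccccc1CCCCCCC[P+](c1ccccc1)(c1ccccc1)c1ccccc1 | intermediate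
14 | (7-phenylheptylidene)triphenylphosphorane | c1ccccc1CCCCCCC=P(c1ccccc1)(c1ccccc1)c1ccccc1 | intermediate
15 | tert-butyl({(3R,6R)-3,6-dimethyl-6-[(1Z)-8-phenyloct-1-en-1-yl]-1,2-dioxan-3-yl}methoxy)dimethylsilane | C[C@]1(/C=C\CCCCCCc2ccccc2)CC[C@](C)(CO[Si](C)(C)C(C)(C)C)OO1 | intermediate
16 | {(3R,6R)-3,6-dimethyl-6-[(1Z)-8-phenyloct-1-en-1-yl]-1,2-dioxan-3-yl}methanol | C[C@]1(/C=C\CCCCCCc2ccccc2)CC[C@](C)(CO)OO1 | intermediate
17 | (3R,6R)-3,6-dimethyl-6-[(1Z)-8-phenyloct-1-en-1-yl]-1,2-dioxane-3-carbaldehyde | C[C@]1(/C=C\CCCCCCc2ccccc2)CC[C@](C)(C=O)OO1 | intermediate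
18 | trimethyl phosphonoacetate | COC(=O)CP(=O)(OC)OC | starting material
19 | methyl (2E)-3-{(3R,6R)-3,6-dimethyl-6-[(1Z)-8-phenyloct-1-en-1-yl]-1,2-dioxan-3-yl}prop-2-enoate | C[C@]1(/C=C\CCCCCCc2ccccc2)CC[C@](C)(/C=C/C(=O)OC)OO1 | intermediate
20 | methyl 3-[(3R,6S)-3,6-dimethyl-6-(8-phenyloctyl)-1,2-dioxan-3-yl]propanoate | C[C@]1(CCCCCCCCc2ccccc2)CC[C@](C)(CCC(=O)OC)OO1 | intermediate
21 | 3-[(3R,6S)-3,6-dimethyl-6-(8-phenyloctyl)-1,2-dioxan-3-yl]propanoic acid (CNP0390528.1) | C[C@]1(CCCCCCCCc2ccccc2)CC[C@](C)(CCC(=O)O)OO1 | target

Total steps: 15. Longest linear sequence: 14 steps (steps 1–8 and 10–15) from 1.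

Steps most likely to fail

1. Step 6.
- **What may go wrong:** The ring closure may be taken over by the freshly released hydroxymethyl group or by a second molecule of H2O2. The two oxiranes may react with each other or rearrange to carbonyl compounds under the acid. Partial ionisation at the tertiary carbons would erode the inversion.
- **Fallback (known chemistry only, sets out from 6 and rejoins at 10):**
  - One oxirane of 6 is isomerised with one equivalent of Et2Al(TMP) (TMP = 2,2,6,6-tetramethylpiperidide), a base-induced epoxide-to-allylic-alcohol rearrangement with unreacted 6 recovered. This gives the epoxy allylic alcohol F1, which is silylated (TBSCl, imidazole) to the silyl ether F2.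
  - Mukaiyama–Isayama peroxysilylation (Co(thd)2, thd = 2,2,6,6-tetramethylheptane-3,5-dionate, O2, Et3SiH, 1,2-dichloroethane) installs the tertiary peroxide as the triethylsilyl peroxide F3, a mixture of epimers at the new carbon.
  - Brief K2CO3/MeOH at 0 °C frees the hydroperoxide F4. Amberlyst-15 in CH2Cl2 then closes the ring by the established acid-promoted 6-exo opening of the remaining (S)-oxirane with inversion.
  - No hydroxyl competes because the only one present is silylated, and no second epoxide or external H2O2 is involved.
  - The trans product is 10 itself, so step 7 is skipped as well. The cis epimer F5 is removed by chromatography.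

2. Step 2.
- **What may go wrong:** The radical may be over-oxidised to a cation and trapped by solvent. Hydrogen abstraction may compete with coupling. The anode may passivate. The dioxolanone may undergo methanolysis as the catholyte turns alkaline.
- **Fallback (sets out from 2 and rejoins at 3):**
  - Acid 2 is esterified with N-hydroxyphthalimide (DIC, DMAP cat., CH2Cl2) to the redox-active ester F6.
  - F6 is homocoupled by nickel-catalysed reductive, doubly decarboxylative alkyl–alkyl coupling (NiCl2·glyme, 2,2':6',2''-terpyridine, Zn or cathodic current, DMF).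
  - The radical is now generated by reduction in an aprotic medium, so the cation pathway and solvolysis of the dioxolanone are both closed.

3. Step 14.
- **What may go wrong:** Hydrogen transfer may stall because each alkene sits beside a quaternary carbon, and diimide would then be lost by disproportionation faster than it is consumed. The unstrained E-enoate is judged the more stubborn of the two.
- **Fallback (sets out from 17 and rejoins at 21):**
  - The enoate is never made. Aldehyde 17, Meldrum's acid and Hantzsch ester with catalytic L-proline undergo three-component reductive alkylation. Knoevenagel condensation gives the alkylidene Meldrum's acid F7, and hydride transfer in the same flask gives the alkyl Meldrum's acid F8.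
  - Warming F8 in pyridine/water hydrolyses and decarboxylates it to the alkenyl acid F9. The temperature stays well below the decomposition range of a di-tertiary peroxide.
  - Only the strained Z-alkene then remains for diimide (KO2CN=NCO2K, AcOH), which leads directly to 21, so steps 13 and 15 fall away.

Further compounds
F1 | step 6 | 2-methylidene-4-[(2S)-2-methyloxiran-2-yl]butan-1-ol | C=C(CO)CC[C@@]1(C)CO1
F2 | step 6 | tert-butyldimethyl({2-methylidene-4-[(2S)-2-methyloxiran-2-yl]butyl}oxy)silane | C=C(CO[Si](C)(C)C(C)(C)C)CC[C@@]1(C)CO1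
F3 | step 6 | tert-butyl{2-methyl-4-[(2S)-2-methyloxiran-2-yl]-2-[(triethylsilyl)peroxy]butoxy}dimethylsilane (both epimers at C2) | CC[Si](CC)(CC)OOC(C)(CO[Si](C)(C)C(C)(C)C)CC[C@@]1(C)CO1
F4 | step 6 | 1-[(tert-butyldimethylsilyl)oxy]-2-methyl-4-[(2S)-2-methyloxiran-2-yl]butan-2-yl hydroperoxide (both epimers at C2) | OOC(C)(CO[Si](C)(C)C(C)(C)C)CC[C@@]1(C)CO1
F5 | step 6 | [(3R,6S)-6-{[(tert-butyldimethylsilyl)oxy]methyl}-3,6-dimethyl-1,2-dioxan-3-yl]methanol (cis epimer) | C[C@]1(CO)CC[C@@](C)(CO[Si](C)(C)C(C)(C)C)OO1
F6 | step 2 | 1,3-dioxoisoindolin-2-yl 2-[(4S)-2,2,4-trimethyl-5-oxo-1,3-dioxolan-4-yl]acetate | C[C@@]1(CC(=O)ON2C(=O)c3ccccc3C2=O)OC(C)(C)OC1=O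
F7 | step 14 | 5-({(3R,6R)-3,6-dimethyl-6-[(1Z)-8-phenyloct-1-en-1-yl]-1,2-dioxan-3-yl}methylidene)-2,2-dimethyl-1,3-dioxane-4,6-dione | C[C@]1(/C=C\CCCCCCc2ccccc2)CC[C@](C)(C=C2C(=O)OC(C)(C)OC2=O)OO1
F8 | step 14 | 5-({(3R,6R)-3,6-dimethyl-6-[(1Z)-8-phenyloct-1-en-1-yl]-1,2-dioxan-3-yl}methyl)-2,2-dimethyl-1,3-dioxane-4,6-dione | C[C@]1(/C=C\CCCCCCc2ccccc2)CC[C@](C)(CC2C(=O)OC(C)(C)OC2=O)OO1
F9 | step 14 | 3-{(3R,6R)-3,6-dimethyl-6-[(1Z)-8-phenyloct-1-en-1-yl]-1,2-dioxan-3-yl}propanoic acid | C[C@]1(/C=C\CCCCCCc2ccccc2)CC[C@](C)(CCC(=O)O)OO1
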